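Everything rests on excising C3 from ring C of the flavone. This contracts the pyranone to a furan and leads back to a 2-aryl-3-methoxybenzofuran that already holds O1, the future C4 oxygen and all seven aryl methoxy groups. The feature exploited is the C2=C3(OMe) enol ether bond of that furan ring (flavone C2 and C4), the most nucleophilic pi bond in the molecule. In one operation dichlorocarbene delivers the missing carbon, forms C2-C3 and C3-C4, expands the five-membered ring to ring C and unmasks the C4 carbonyl. The precursor comes from a Negishi union of a ring A benzofuran and a ring B bromide. Hydrogenolysis of the C3 chloride ends the route.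

Key step: step 9

Remark on the chemistry: the target has no stereocentre, so nothing has to be set. The only stereogenic species on the main line, the transient cyclopropane of the key step, is racemic and is drawn as one enantiomer.

Step 1
Reactants: 1 3,4,5-trimethoxyphenol
Product: 2 1,2,3,5-tetramethoxybenzene
Conditions: MeI (1.5 equiv), K2CO3, acetone, reflux
Reagents that add atoms: iodomethane, CI
Why: Williamson ether synthesis on the only acidic, unhindered OH group of the molecule.

Step 2
Reactants: 2 1,2,3,5-tetramethoxybenzene
Product: 4 2-chloro-1-(2-hydroxy-3,4,6-trimethoxyphenyl)ethan-1-one, via tetramethoxyphenyl chloromethyl ketone 3 (not isolated)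
Conditions: ClCH2COCl (1.2 equiv), AlCl3 (2.5 equiv), CH2Cl2, 0 °C to rt; then ice/1 M HCl
Reagents that add atoms: chloroacetyl chloride, O=C(Cl)CCl
Why: Friedel-Crafts acylation at one of the two symmetry-equivalent free positions gives 3, and AlCl3 chelated to the new carbonyl then cleaves the ortho methoxy group that is buttressed by a second methoxy neighbour (twisted out of conjugation, more Lewis basic and more strained than the other ortho ether), the selectivity established for hindered-ether cleavage in 2,3,4,6-tetraalkoxyaryl ketones.

Step 3
Reactants: 4 2-chloro-1-(2-hydroxy-3,4,6-trimethoxyphenyl)ethan-1-one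
Product: 5 4,6,7-trimethoxybenzofuran-3(2H)-one
Conditions: NaOAc (3 equiv), MeOH, reflux
Reagents that add atoms: none
Why: Intramolecular Williamson etherification (5-exo-tet) of the phenoxide on the alpha-chloro ketone, the standard coumaran-3-one closure, run with a base too weak to provoke aldol self-condensation.

Step 4
Reactants: 5 4,6,7-trimethoxybenzofuran-3(2H)-one
Product: 6 3,4,6,7-tetramethoxybenzofuran
Conditions: HC(OMe)3 (5 equiv), p-TsOH·H2O (5 mol %), MeOH, reflux; Et3N quench
Reagents that add atoms: trimethyl orthoformate, COC(OC)OC
Why: Acid-catalysed enol etherification with an orthoester, in which the hemiketal ionises to an oxocarbenium ion stabilised by the 4- and 6-methoxy groups, loss of a C2 proton gives the aromatic furan, the orthoformate removes water, and C-methylation is impossible.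

Step 5
Reactants: 7 2,3,4-trimethoxybenzaldehyde
Product: 9 2,3,4-trimethoxyphenol, via aryl formate 8 (not isolated)
Conditions: 30% aq H2O2 (1.3 equiv), H2SO4 (cat.), MeOH, rt
Reagents that add atoms: hydrogen peroxide, OO
Why: Acid-catalysed Dakin oxidation (Baeyer-Villiger-type migration of the electron-rich aryl group in the peroxyhemiacetal), followed by methanolysis of formate 8 in the same flask.

Step 6
Reactants: 9 2,3,4-trimethoxyphenol
Product: 10 1,2,3,4-tetramethoxybenzene
Conditions: MeI (1.5 equiv), K2CO3, acetone, reflux
Reagents that add atoms: iodomethane, CI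
Why: Williamson ether synthesis on the single phenolic OH group.

Step 7
Reactants: 10 1,2,3,4-tetramethoxybenzene
Product: 11 1-bromo-2,3,4,5-tetramethoxybenzene
Conditions: NBS (1.0 equiv), MeCN, 0 °C to rt
Reagents that add atoms: N-bromosuccinimide, O=C1CCC(=O)N1Br
Why: Electrophilic aromatic bromination in which the two free positions are equivalent by symmetry and the first bromine slows a second substitution, so one equivalent of NBS should stop at the monobromide.

Step 8
Reactants: 6 3,4,6,7-tetramethoxybenzofuran; 11 1-bromo-2,3,4,5-tetramethoxybenzene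
Product: 14 3,4,6,7-tetramethoxy-2-(2,3,4,5-tetramethoxyphenyl)benzofuran, via 2-lithiobenzofuran 12 (not isolated), via benzofuran-2-ylzinc chloride 13 (not isolated)
Conditions: n-BuLi (1.05 equiv), THF, -78 °C; ZnCl2 (1.1 equiv), -78 °C to rt; 11, Pd(OAc)2 (2 mol %), SPhos (4 mol %), THF, 60 °C
Reagents that add atoms: none
Why: Negishi coupling, in which n-BuLi at -78 °C removes the furan C2-H (alpha to O1 and next to the coordinating 3-methoxy group) faster than the C5-H between two methoxy groups, and the derived zinc reagent couples with the electron-rich, ortho-substituted bromide under a bulky biarylphosphine palladium catalyst.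

Step 9
Reactants: 14 3,4,6,7-tetramethoxy-2-(2,3,4,5-tetramethoxyphenyl)benzofuran; 15 chloroform
Product: 18 3-chloro-5,7,8-trimethoxy-2-(2,3,4,5-tetramethoxyphenyl)chromen-4-one, via dichlorocyclopropane adduct 16 (not isolated), via 3-chloro-4-methoxyflavylium chloride 17 (not isolated)
Conditions: KOtBu (6 equiv), CHCl3 (8 equiv, slow addition), toluene, -15 °C to rt, then 40 °C; 1 M HCl/THF work-up
Reagents that add atoms: chloroform (15), ClC(Cl)Cl
Why: Proposed new method: dichlorocarbene, released from chloroform by alpha-elimination, is attacked by the nucleophilic C2 of the C2=C3(OMe) enol ether and closes to the cis-fused gem-dichlorocyclopropane 16, which is too strained and too donor-flanked to persist. Ionisation of the endo chloride, always available in a gem-dichloride, is coupled to disrotatory cleavage of the shared C2-C3 bond and pushed by O1 and the 3-methoxy oxygen; this gives the aromatic flavylium chloride 17, so the six-membered ring C arises by one-carbon ring expansion of the furan and not by cyclisation of an open chain. The chloride counter-ion then dealkylates the activated O-methyl group by SN2 attack, releasing chloromethane and the pyranone carbonyl, and any cation intercepted by tert-butoxide as a chromene ketal is funnelled to the same ketone by the dilute acid work-up. The closest known reaction types are the Ciamician-Dennstedt halocarbene expansion of indoles and benzofurans and the dihalocarbene homologation of cyclic enol ethers to alpha-halo enones. No stereocentre survives, since the two transient centres of 16 are tied cis by the ring fusion and are erased on opening. The step needs chemoselectivity for the furan double bond over two polymethoxyarene rings, secured by the enol ether polarisation and the weak aromaticity of the furan; a second addition is excluded because the product alkene is an electron-poor chloro enone, and keeping chloroform in excess over KOtBu leaves no base to attack the base-sensitive product.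

Step 10
Reactants: 18 3-chloro-5,7,8-trimethoxy-2-(2,3,4,5-tetramethoxyphenyl)chromen-4-one
Product: 19 5,7,8-trimethoxy-2-(2,3,4,5-tetramethoxyphenyl)chromen-4-one (target)
Conditions: H2 (1 atm), 10% Pd/C, Et3N (1.5 equiv), EtOAc/MeOH, rt
Reagents that add atoms: none
Why: Catalytic hydrodehalogenation, in which zerovalent palladium inserts into the carbonyl-activated C3-Cl bond, Et3N traps HCl, and the conjugated C2=C3 bond of a flavone tolerates Pd/C at one atmosphere, as in routine hydrogenolysis of flavone benzyl ethers.

Compound list
1 | 3,4,5-trimethoxyphenol | COc1cc(O)cc(OC)c1OC | starting material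
2 | 1,2,3,5-tetramethoxybenzene | COc1cc(OC)c(OC)c(OC)c1 | intermediate
3 | 2-chloro-1-(2,3,4,6-tetramethoxyphenyl)ethan-1-one (not isolated) | COc1cc(OC)c(C(=O)CCl)c(OC)c1OC | intermediate
4 | 2-chloro-1-(2-hydroxy-3,4,6-trimethoxyphenyl)ethan-1-one | COc1cc(OC)c(C(=O)CCl)c(O)c1OC | intermediate
5 | 4,6,7-trimethoxybenzofuran-3(2H)-one | COc1cc(OC)c2c(c1OC)OCC2=O | intermediate
6 | 3,4,6,7-tetramethoxybenzofuran | COc1cc(OC)c2c(OC)coc2c1OC | intermediate
7 | 2,3,4-trimethoxybenzaldehyde | COc1ccc(C=O)c(OC)c1OC | starting material
8 | 2,3,4-trimethoxyphenyl formate (not isolated) | COc1ccc(OC=O)c(OC)c1OC | intermediate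
9 | 2,3,4-trimethoxyphenol | COc1ccc(O)c(OC)c1OC | intermediate
10 | 1,2,3,4-tetramethoxybenzene | COc1ccc(OC)c(OC)c1OC | intermediate
11 | 1-bromo-2,3,4,5-tetramethoxybenzene | COc1cc(Br)c(OC)c(OC)c1OC | intermediate
12 | (3,4,6,7-tetramethoxybenzofuran-2-yl)lithium (not isolated) | [Li]c1oc2c(OC)c(OC)cc(OC)c2c1OC | intermediate
13 | (3,4,6,7-tetramethoxybenzofuran-2-yl)zinc chloride (not isolated) | Cl[Zn]c1oc2c(OC)c(OC)cc(OC)c2c1OC | intermediate
14 | 3,4,6,7-tetramethoxy-2-(2,3,4,5-tetramethoxyphenyl)benzofuran | COc1cc(OC)c2c(OC)c(-c3cc(OC)c(OC)c(OC)c3OC)oc2c1OC | intermediate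
15 | chloroform | ClC(Cl)Cl | starting material
16 | 1,1-dichloro-3,4,6,6b-tetramethoxy-1a-(2,3,4,5-tetramethoxyphenyl)-1a,6b-dihydro-1H-cyclopropa[b]benzofuran, cis-fused, racemic, one enantiomer drawn (not isolated) | COc1cc(OC)c2c(c1OC)O[C@@]1(c3cc(OC)c(OC)c(OC)c3OC)C(Cl)(Cl)[C@@]21OC | intermediate
17 | 3-chloro-4,5,7,8-tetramethoxy-2-(2,3,4,5-tetramethoxyphenyl)chromenylium chloride (not isolated) | COc1cc(OC)c2c(OC)c(Cl)c(-c3cc(OC)c(OC)c(OC)c3OC)[o+]c2c1OC.[Cl-] | intermediate
18 | 3-chloro-5,7,8-trimethoxy-2-(2,3,4,5-tetramethoxyphenyl)chromen-4-one | COc1cc(-c2oc3c(OC)c(OC)cc(OC)c3c(=O)c2Cl)c(OC)c(OC)c1OC | intermediate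
19 | 5,7,8-trimethoxy-2-(2,3,4,5-tetramethoxyphenyl)chromen-4-one (5,7,8,2',3',4',5'-heptamethoxyflavone) | COc1cc(-c2cc(=O)c3c(OC)cc(OC)c(OC)c3o2)c(OC)c(OC)c1OC | target

Total step count: 10. Longest linear sequence: 7 (steps 1, 2, 3, 4, 8, 9, 10); steps 5 to 7 form the ring B branch.

Steps most likely to fail

1. Step 9.
   - Risk: capture of the short-lived carbene by the crowded, tetrasubstituted furan bond may be too slow relative to its consumption by tert-butoxide and tert-butanol. The cationic intermediate or the chloro enone may also be degraded by residual base.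
   - Fallback (known chemistry, classical chalcone route): it sets out from 4 and 11 and comes back at 19.
   - Zinc dust in AcOH at rt removes the alpha chlorine of 4 and should give 2'-hydroxy-3',4',6'-trimethoxyacetophenone F1.
   - Bromine-lithium exchange on 11 (n-BuLi, THF, -78 °C) followed by DMF should give 2,3,4,5-tetramethoxybenzaldehyde F2.
   - Claisen-Schmidt condensation of the two (KOH, EtOH, rt) should give the (E)-2'-hydroxychalcone F3.
   - Oxidative cyclisation of the chalcone with catalytic I2 in DMSO at 120 °C should give 19.

2. Step 8.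
   - Risk: deprotonation may spread to the C5-H between two methoxy groups. Oxidative addition into the electron-rich, ortho-substituted bromide may also be slow enough for protodemetalation and homocoupling of the zinc reagent to take over.
   - Fallback (aryl group enters at the ketone stage, which also bypasses step 4): it sets out from 5 and 11 and comes back at 14.
   - Palladium-catalysed ketone alpha-arylation (Pd(OAc)2, XPhos, NaOtBu 2.2 equiv, toluene, 80 °C, argon) should give racemic 4,6,7-trimethoxy-2-(2,3,4,5-tetramethoxyphenyl)benzofuran-3(2H)-one F4.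
   - The enolate of this ketone is O-methylated with the hard electrophile Me2SO4 (Cs2CO3, DMF, rt) to give 14.

3. Step 10.
   - Risk: saturation of the C2=C3 bond may compete with cleavage of the hindered C3-Cl bond.
   - Fallback (reduce through, then re-oxidise): it sets out from 18 and comes back at 19.
   - The hydrogenation is allowed, or driven (H2 4 atm, 10% Pd/C, Et3N, EtOH), to proceed to racemic 5,7,8-trimethoxy-2-(2,3,4,5-tetramethoxyphenyl)chroman-4-one F5.
   - The crude material is dehydrogenated with catalytic I2 in DMSO at 120 °C, the standard flavanone-to-flavone oxidation, to give 19.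

Further compounds
F1 | step 9 | 1-(2-hydroxy-3,4,6-trimethoxyphenyl)ethan-1-one | CC(=O)c1c(O)c(OC)c(OC)cc1OC
F2 | step 9 | 2,3,4,5-tetramethoxybenzaldehyde | COc1cc(C=O)c(OC)c(OC)c1OC
F3 | step 9 | (E)-1-(2-hydroxy-3,4,6-trimethoxyphenyl)-3-(2,3,4,5-tetramethoxyphenyl)prop-2-en-1-one | COc1cc(OC)c(C(=O)/C=C/c2cc(OC)c(OC)c(OC)c2OC)c(O)c1OC
F4 | step 8 | 4,6,7-trimethoxy-2-(2,3,4,5-tetramethoxyphenyl)benzofuran-3(2H)-one (racemic) | COc1cc(OC)c2c(c1OC)OC(c1cc(OC)c(OC)c(OC)c1OC)C2=O
F5 | step 10 | 5,7,8-trimethoxy-2-(2,3,4,5-tetramethoxyphenyl)chroman-4-one (racemic) | COc1cc(C2CC(=O)c3c(OC)cc(OC)c(OC)c3O2)c(OC)c(OC)c1OC
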